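All runs stem from a simulated flask from invented constants, and the scatter is random.

Saturday's run is the earlier run whose charge of Q lies next to alpha's, so I start from it.

| flask | Q | Z | G | remark | time |
|---|---|---|---|---|---|
| Thursday's | 0.13 M | 14 mM | 7 mM | run made earlier |  |
| Monday's | 0.19 M | 14 mM | 7 mM | run made earlier |  |
| Saturday's | 0.28 M | 14 mM | 7 mM | run made earlier |  |
| alpha | 0.27 M | 14 mM | 7.0 mM |  | 5.0 d |
| gamma | 0.15 M | 14 mM | 7.0 mM |  | 5.0 d |

- Thursday's (time / d: E / %): 0.625: 30; 1.25: 42; 2.00: 51; 3.00: 55; 4.00: 53
- Monday's (time / d: E / %): 0.333: 22; 0.833: 40; 1.67: 54; 2.50: 59; 4.00: 63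
- Saturday's (time / d: E / %): 0.333: 23; 0.833: 46; 1.67: 57; 2.50: 63; 4.00: 66

(scatter of a reading: 1.5 percentage points)

- the average divides the monomer in chains by the number of chains begun, living and dead together
- the earlier runs do not show the number of chains; that part of a forecast is a guess

- which of the two ends with the longer chains by the average number of monomer units in a chain (chains begun, living or dead) ("neither" if they lie within 10 %) (alpha / gamma / neither)
- average number of monomer units in a chain (chains begun, living or dead) at the end, alpha
- average number of monomer units in a chain (chains begun, living or dead) at the end, gamma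

I read that run in slow motion. In the first instants I take Z to begin the chains, though the readings show neither Z nor G, and E reads 23 % after 0.333 d. In the middle E still climbs, from 46 % at 0.833 d to 57 % at 1.67 d. At the end the longer stretch up to 4.00 d adds 9 percentage points, less than the opening did, so the curve is levelling off with 0.0952 M of Q not read as E.

What matters for length is the plateau [E] over [Z] as charged, the units per Z charged, which is the theoretical degree of polymerization. If every Z begins one chain, this is the average length; any Z lost without beginning a chain means fewer chains and longer ones. Saturday's last percentage on alpha's charge gives 12.7. For gamma, the mean of the last readings of Thursday's and Monday's runs gives 6.21. So I expect alpha to be longer, and I commit to these two numbers as my estimates.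

The forecast says alpha, with 13 for alpha and 6.2 for gamma, on the ground “My guess is one chain per Z”.

The flask gives alpha, with 20.5 against 11.5 for gamma.

    X + E → L (k = 4.80 × 10⁻⁵ L mol⁻¹ s⁻¹)
    Q + Z → X + E (k = 0.00560 L mol⁻¹ s⁻¹)
    Z + G → D (k = 0.220 L mol⁻¹ s⁻¹)
    E + X → Q + X, rate k4*[X] as long as [E] is above zero (k = 6.00 × 10⁻⁵ s⁻¹)
    Q + X → E + X, rate k5*[X]*[Q] (k = 0.00130 L mol⁻¹ s⁻¹)

Alpha ends longer than gamma, and the main reason is the difference in concentration of Q: gamma charged with alpha's Q gives 20.5 against its own 11.5. Alpha ends at 1.61 times my estimate, and the reaction of Z with G to D is a part of that excess: the run of alpha without that step gives 13.9 against my 12.7.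

In the neighbour that is gamma with 0.38 M of Q, the units per Z charged, with Saturday's last percentage held, come to 17.9. The computed flask gives 26.7, with E at 67.3 %.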